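**Retrosynthetic overview**

1. Target 23 is the myristate of (3S,5R,6S)-5,6-epoxy-3-hydroxy-β-ionone; the ester, the C7=C8 enone (Wittig on a C6 aldehyde) and the C5–C6 oxirane (Sharpless epoxidation of the C6 hydroxymethyl allylic alcohol) are removed in that order.
2. Feature on which the route rests: in the six-membered carbocycle (C1 gem-dimethyl carbon, C3 ester carbinol, C5/C6 oxirane carbons) the oxygens on C3 and C5 are 1,3-related, so with C5 as a ketone C3–C4 is an aldol bond, and C5–C6–C7 is a β-keto ester whose enol triflate accepts the C5 methyl.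
3. Key disconnection C3–C4: (R)-proline enamine aldol of keto aldehyde 9, which closes the carbocycle and sets C3.
4. Keto aldehyde 9 comes in four steps from diethyl isopropylidenemalonate: allyl conjugate addition (quaternary C1), Krapcho, Claisen acetylation, ozonolysis.
5. Ring order: carbocycle first (step 5), oxirane second (step 10).

Key step: step 5

**Remarks before the steps**

- Target atoms are referred to by ionone numbering (C1 gem-dimethyl carbon, C3 carbinol, C5/C6 oxirane carbons, C7–C10 side chain); the names of intermediates carry their own IUPAC locants.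
- Assumption: the sense of induction in step 5 is a prediction from the Hajos–Parrish-type transition-state model, and D-proline is chosen on that basis.
- The C3 carbinol keeps one spatial arrangement from 11 to 23. Its descriptor is S in 11–14, R in 15 and 16, and S from 17 on, only because the CIP ranking of the two ring CH2 branches changes.

**Route**

Step 1
Reactants: 1 diethyl isopropylidenemalonate; 2 allylmagnesium bromide
Product: 3 diethyl 2-(2-methylpent-4-en-2-yl)propanedioate
Conditions: CuI (10 mol%), THF, −30 → 0 °C; aq. NH4Cl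
Reagents that add atoms: none
Why: Copper-catalysed conjugate (Michael) addition of the allyl Grignard reagent to the doubly activated alkylidene malonate builds the quaternary C1 without competing 1,2-addition.

Step 2
Reactants: 3 diethyl 2-(2-methylpent-4-en-2-yl)propanedioate
Product: 4 ethyl 3,3-dimethylhex-5-enoate
Conditions: LiCl, H2O, DMSO, 160 °C
Reagents that add atoms: none
Why: Krapcho dealkoxycarbonylation removes one ester group of the monosubstituted malonate under neutral halide conditions that leave the terminal alkene untouched.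

Step 3
Reactants: 4 ethyl 3,3-dimethylhex-5-enoate; 5 acetyl chloride
Product: 7 ethyl 2-acetyl-3,3-dimethylhex-5-enoate, via lithium ester enolate 6 (not isolated)
Conditions: LDA (1.05 equiv), THF, −78 °C; enolate solution added to AcCl (1.5 equiv), THF, −78 °C; aq. NH4Cl
Reagents that add atoms: none
Why: Claisen-type C-acylation of a lithium ester enolate by an acid chloride at −78 °C, run by inverse addition so that the enolate meets excess acid chloride and is not quenched by the more acidic β-keto ester product, installs the acetyl group that supplies C5 and C4.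

Step 4
Reactants: 7 ethyl 2-acetyl-3,3-dimethylhex-5-enoate
Product: 9 ethyl 2-acetyl-3,3-dimethyl-5-oxopentanoate, via secondary ozonide 8 (not isolated)
Conditions: O3, CH2Cl2, −78 °C (Sudan red end point); Me2S, −78 °C → rt
Reagents that add atoms: ozone, [O-][O+]=O
Why: Ozonolysis with reductive work-up cleaves the only C=C bond to the C3 aldehyde, and the β-keto ester, held mostly in its keto form by the bulky α-substituent, should survive when ozone is stopped at the indicator end point.

Step 5
Reactants: 9 ethyl 2-acetyl-3,3-dimethyl-5-oxopentanoate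
Product: 11 ethyl (4S)-4-hydroxy-2,2-dimethyl-6-oxocyclohexane-1-carboxylate (C1 epimers and enol form), via terminal proline enamine 10 (not isolated)
Conditions: D-proline [(R)-proline] (20 mol%), DMSO (0.05 M), rt
Reagents that add atoms: none
Why: Proposed new method: (R)-proline condenses with the methyl ketone to the less substituted enamine 10 (the conjugated enamino ester is blocked by allylic strain against the tert-alkyl group on C6), whose CH2 carbon C4 adds to the C3 aldehyde while the carboxylic acid hydrogen-bonds the aldehyde oxygen, and hydrolysis of the iminium ion returns the catalyst. The closest known reaction type is the Hajos–Parrish–Eder–Sauer–Wiechert proline aldolisation (ketone enamine, same closure mode), together with proline-catalysed cyclisation of dialdehydes and the non-asymmetric acid- or base-promoted closure of 2-acyl-5-oxopentanoates to 6-oxocyclohexanecarboxylates; a γ-enamine of a β-keto ester adding to an aldehyde is the untested part. The six-membered ring closes in the 6-(enolendo)-exo-trig mode, since both enamine carbons (C4 and C5) end up in the ring, through a chair-like transition state. The new stereocentre C3 is controlled by the catalyst alone: in the anti-enamine, acid-bound transition state the tether holds C2 gauche to C5 on the ester side with the oxygen turned to the acid, so (R)-proline should expose the aldehyde face that leads to (S), by the same model that accounts for the Hajos–Parrish sense. The step needs enantioface selection at the aldehyde and chemoselection for this closure: every other intramolecular aldol pairing would give a four-membered ring, dilution and the neopentyl-type aldehyde slow intermolecular self-aldol reaction, and the epimeric centre at C6 is irrelevant because it becomes sp2 in step 7.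

Step 6
Reactants: 11 ethyl (4S)-4-hydroxy-2,2-dimethyl-6-oxocyclohexane-1-carboxylate
Product: 12 ethyl (4S)-4-[(tert-butyldimethylsilyl)oxy]-2,2-dimethyl-6-oxocyclohexane-1-carboxylate
Conditions: TBSCl, imidazole, DMF, 0 °C → rt
Reagents that add atoms: tert-butyldimethylsilyl chloride (TBSCl), CC(C)(C)[Si](C)(C)Cl
Why: Silylation of the secondary alcohol under Corey conditions blocks retro-aldol cleavage and dehydration in the later basic steps, and any silyl enol ether of the β-keto ester is hydrolysed on aqueous work-up.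

Step 7
Reactants: 12 ethyl (4S)-4-[(tert-butyldimethylsilyl)oxy]-2,2-dimethyl-6-oxocyclohexane-1-carboxylate
Product: 14 ethyl (4S)-4-[(tert-butyldimethylsilyl)oxy]-6,6-dimethyl-2-{[(trifluoromethyl)sulfonyl]oxy}cyclohex-1-ene-1-carboxylate, via sodium enolate 13 (not isolated)
Conditions: NaH, THF, 0 °C; PhNTf2, 0 °C → rt
Reagents that add atoms: N-phenylbis(trifluoromethanesulfonimide) (PhNTf2), O=S(=O)(N(c1ccccc1)S(=O)(=O)C(F)(F)F)C(F)(F)F
Why: Enol triflate formation: NaH removes the most acidic proton (C6–H between ketone and ester, so no C4 enolate arises that could expel the β-silyloxy group) and the stabilised enolate is sulfonylated on oxygen.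

Step 8
Reactants: 14 ethyl (4S)-4-[(tert-butyldimethylsilyl)oxy]-6,6-dimethyl-2-{[(trifluoromethyl)sulfonyl]oxy}cyclohex-1-ene-1-carboxylate
Product: 15 ethyl (4R)-4-[(tert-butyldimethylsilyl)oxy]-2,6,6-trimethylcyclohex-1-ene-1-carboxylate
Conditions: Me2CuLi (from MeLi and CuI), THF, −78 → −20 °C; aq. NH4Cl
Reagents that add atoms: lithium dimethylcuprate (Me2CuLi), [Li+].C[Cu-]C
Why: Cuprate coupling of a β-(triflyloxy) enoate (conjugate addition–elimination) replaces the triflate by the C5 methyl group and keeps the tetrasubstituted alkene in place.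

Step 9
Reactants: 15 ethyl (4R)-4-[(tert-butyldimethylsilyl)oxy]-2,6,6-trimethylcyclohex-1-ene-1-carboxylate
Product: 16 [(4R)-4-[(tert-butyldimethylsilyl)oxy]-2,6,6-trimethylcyclohex-1-en-1-yl]methanol
Conditions: DIBAL (2.5 equiv), CH2Cl2, −78 → 0 °C; aq. potassium sodium tartrate
Reagents that add atoms: none
Why: DIBAL reduces the hindered α,β-unsaturated ester by 1,2-hydride delivery to the allylic alcohol and leaves the silyl ether intact.

Step 10
Reactants: 16 [(4R)-4-[(tert-butyldimethylsilyl)oxy]-2,6,6-trimethylcyclohex-1-en-1-yl]methanol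
Product: 17 [(1R,4S,6R)-4-[(tert-butyldimethylsilyl)oxy]-2,2,6-trimethyl-7-oxabicyclo[4.1.0]heptan-1-yl]methanol
Conditions: Ti(OiPr)4 (1.0 equiv), D-(−)-diethyl tartrate (1.2 equiv), TBHP, 4 Å MS, CH2Cl2, −20 °C
Reagents that add atoms: tert-butyl hydroperoxide (TBHP), CC(C)(C)OO
Why: Katsuki–Sharpless asymmetric epoxidation: with D-(−)-diethyl tartrate the titanium tartrate peroxide complex should deliver oxygen to the alkene face anti to the C3 silyloxy group (reagent control, expected to be matched with the steric bias of that group), which sets C5 and C6 of the oxirane in one step.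

Step 11
Reactants: 17 [(1R,4S,6R)-4-[(tert-butyldimethylsilyl)oxy]-2,2,6-trimethyl-7-oxabicyclo[4.1.0]heptan-1-yl]methanol
Product: 18 (1S,4S,6R)-4-[(tert-butyldimethylsilyl)oxy]-2,2,6-trimethyl-7-oxabicyclo[4.1.0]heptane-1-carbaldehyde
Conditions: (nPr4N)RuO4 (TPAP, 5 mol%), NMO, 4 Å MS, CH2Cl2, rt
Reagents that add atoms: none
Why: Ley–Griffith oxidation converts the neopentyl-type primary alcohol into the aldehyde under neutral conditions that do not open the oxirane, and the α-carbon is quaternary, so nothing can epimerise.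

Step 12
Reactants: 18 (1S,4S,6R)-4-[(tert-butyldimethylsilyl)oxy]-2,2,6-trimethyl-7-oxabicyclo[4.1.0]heptane-1-carbaldehyde; 19 1-(triphenylphosphoranylidene)propan-2-one
Product: 20 (3E)-4-[(1S,4S,6R)-4-[(tert-butyldimethylsilyl)oxy]-2,2,6-trimethyl-7-oxabicyclo[4.1.0]heptan-1-yl]but-3-en-2-one
Conditions: toluene, 100 °C
Reagents that add atoms: none
Why: Wittig olefination with a stabilised acyl ylide should give the (E)-enone selectively and needs no base that could touch the oxirane.

Step 13
Reactants: 20 (3E)-4-[(1S,4S,6R)-4-[(tert-butyldimethylsilyl)oxy]-2,2,6-trimethyl-7-oxabicyclo[4.1.0]heptan-1-yl]but-3-en-2-one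
Product: 21 (3E)-4-[(1S,4S,6R)-4-hydroxy-2,2,6-trimethyl-7-oxabicyclo[4.1.0]heptan-1-yl]but-3-en-2-one
Conditions: TBAF, AcOH, THF, 0 °C → rt
Reagents that add atoms: none
Why: Fluoride-mediated desilylation, buffered with acetic acid so that no free alkoxide or strong acid is present to open the oxirane, releases the C3 alcohol.

Step 14
Reactants: 21 (3E)-4-[(1S,4S,6R)-4-hydroxy-2,2,6-trimethyl-7-oxabicyclo[4.1.0]heptan-1-yl]but-3-en-2-one; 22 myristoyl chloride (tetradecanoyl chloride)
Product: 23 (1R,3S,6S)-1,5,5-trimethyl-6-[(1E)-3-oxobut-1-en-1-yl]-7-oxabicyclo[4.1.0]heptan-3-yl tetradecanoate (CNP0118807.1)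
Conditions: pyridine, DMAP (cat.), CH2Cl2, 0 °C → rt
Reagents that add atoms: none
Why: DMAP-catalysed acylation of the secondary alcohol with the acid chloride (nucleophilic catalysis) forms the myristate on oxygen with retention at C3.

**Compound list**

1 | diethyl isopropylidenemalonate | CCOC(=O)C(=C(C)C)C(=O)OCC | starting material
2 | allylmagnesium bromide | C=CC[Mg]Br | starting material
3 | diethyl 2-(2-methylpent-4-en-2-yl)propanedioate | CCOC(=O)C(C(=O)OCC)C(C)(C)CC=C | intermediate
4 | ethyl 3,3-dimethylhex-5-enoate | CCOC(=O)CC(C)(C)CC=C | intermediate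
5 | acetyl chloride | CC(Cl)=O | starting material
6 | lithium 1-ethoxy-3,3-dimethylhexa-1,5-dien-1-olate (enolate of 4; not isolated) | CCOC(O[Li])=CC(C)(C)CC=C | intermediate
7 | ethyl 2-acetyl-3,3-dimethylhex-5-enoate (racemic) | CCOC(=O)C(C(C)=O)C(C)(C)CC=C | intermediate
8 | ethyl 2-acetyl-3,3-dimethyl-4-(1,2,4-trioxolan-3-yl)butanoate (secondary ozonide; not isolated) | CCOC(=O)C(C(C)=O)C(C)(C)CC1OCOO1 | intermediate
9 | ethyl 2-acetyl-3,3-dimethyl-5-oxopentanoate (racemic at the labile C2) | CCOC(=O)C(C(C)=O)C(C)(C)CC=O | intermediate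
10 | (2R)-1-[3-(ethoxycarbonyl)-4,4-dimethyl-6-oxohex-1-en-2-yl]pyrrolidine-2-carboxylic acid (proline enamine; not isolated) | OC(=O)[C@H]1CCCN1C(=C)C(C(=O)OCC)C(C)(C)CC=O | intermediate
11 | ethyl (4S)-4-hydroxy-2,2-dimethyl-6-oxocyclohexane-1-carboxylate (C1 labile) | O[C@H]1CC(C)(C)C(C(=O)OCC)C(=O)C1 | intermediate
12 | ethyl (4S)-4-[(tert-butyldimethylsilyl)oxy]-2,2-dimethyl-6-oxocyclohexane-1-carboxylate | CC(C)(C)[Si](C)(C)O[C@H]1CC(C)(C)C(C(=O)OCC)C(=O)C1 | intermediate
13 | sodium (5S)-5-[(tert-butyldimethylsilyl)oxy]-2-(ethoxycarbonyl)-3,3-dimethylcyclohex-1-en-1-olate (not isolated) | CC(C)(C)[Si](C)(C)O[C@H]1CC(C)(C)C(C(=O)OCC)=C(O[Na])C1 | intermediate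
14 | ethyl (4S)-4-[(tert-butyldimethylsilyl)oxy]-6,6-dimethyl-2-{[(trifluoromethyl)sulfonyl]oxy}cyclohex-1-ene-1-carboxylate | CC(C)(C)[Si](C)(C)O[C@H]1CC(C)(C)C(C(=O)OCC)=C(OS(=O)(=O)C(F)(F)F)C1 | intermediate
15 | ethyl (4R)-4-[(tert-butyldimethylsilyl)oxy]-2,6,6-trimethylcyclohex-1-ene-1-carboxylate | CC(C)(C)[Si](C)(C)O[C@H]1CC(C)(C)C(C(=O)OCC)=C(C)C1 | intermediate
16 | [(4R)-4-[(tert-butyldimethylsilyl)oxy]-2,6,6-trimethylcyclohex-1-en-1-yl]methanol | CC(C)(C)[Si](C)(C)O[C@H]1CC(C)(C)C(CO)=C(C)C1 | intermediate
17 | [(1R,4S,6R)-4-[(tert-butyldimethylsilyl)oxy]-2,2,6-trimethyl-7-oxabicyclo[4.1.0]heptan-1-yl]methanol (oxirane anti to the silyloxy group) | CC(C)(C)[Si](C)(C)O[C@H]1CC(C)(C)[C@]2(CO)O[C@]2(C)C1 | intermediate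
18 | (1S,4S,6R)-4-[(tert-butyldimethylsilyl)oxy]-2,2,6-trimethyl-7-oxabicyclo[4.1.0]heptane-1-carbaldehyde | CC(C)(C)[Si](C)(C)O[C@H]1CC(C)(C)[C@]2(C=O)O[C@]2(C)C1 | intermediate
19 | 1-(triphenylphosphoranylidene)propan-2-one | CC(=O)C=P(c1ccccc1)(c1ccccc1)c1ccccc1 | starting material
20 | (3E)-4-[(1S,4S,6R)-4-[(tert-butyldimethylsilyl)oxy]-2,2,6-trimethyl-7-oxabicyclo[4.1.0]heptan-1-yl]but-3-en-2-one | CC(C)(C)[Si](C)(C)O[C@H]1CC(C)(C)[C@]2(/C=C/C(C)=O)O[C@]2(C)C1 | intermediate
21 | (3E)-4-[(1S,4S,6R)-4-hydroxy-2,2,6-trimethyl-7-oxabicyclo[4.1.0]heptan-1-yl]but-3-en-2-one | O[C@H]1CC(C)(C)[C@]2(/C=C/C(C)=O)O[C@]2(C)C1 | intermediate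
22 | myristoyl chloride (tetradecanoyl chloride) | CCCCCCCCCCCCCC(=O)Cl | starting material
23 | (1R,3S,6S)-1,5,5-trimethyl-6-[(1E)-3-oxobut-1-en-1-yl]-7-oxabicyclo[4.1.0]heptan-3-yl tetradecanoate | CCCCCCCCCCCCCC(=O)O[C@H]1CC(C)(C)[C@]2(/C=C/C(C)=O)O[C@]2(C)C1 | target

**Step count**

Total: 14 steps. Longest linear sequence: 14 steps (from 1; compounds 2, 5, 19 and 22 are bought).

**Steps most likely to fail**

Step 5 (Proposed new method). What may go wrong:
- the hindered ketone may form the terminal enamine too slowly, so that the aldehyde is consumed by intermolecular self-aldol reaction;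
- the aldol may lose water to the enone;
- enantioface selection may be poor.

Fallback by known chemistry, taking the ring and its carbinol from the chiral pool instead of asymmetric catalysis: commercial (4R,6R)-4-hydroxy-2,2,6-trimethylcyclohexan-1-one F1 is silylated (TBSCl, imidazole, DMF) to (4R,6R)-4-[(tert-butyldimethylsilyl)oxy]-2,2,6-trimethylcyclohexan-1-one F2. Deprotonation at the only α-carbon that carries hydrogen (LDA, THF, −78 °C) and trapping with PhNTf2 gives (4R)-4-[(tert-butyldimethylsilyl)oxy]-2,6,6-trimethylcyclohex-1-en-1-yl trifluoromethanesulfonate F3. Palladium-catalysed ethoxycarbonylation of this vinyl triflate (Pd(OAc)2, PPh3, CO 1 atm, EtOH, Et3N, DMF, 70 °C) gives 15. This fallback sets out from none of the numbered compounds, because it replaces steps 1 to 8 as a whole; its entry point is F1, and it comes back to the route at 15.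

Step 3. What may go wrong: the hindered, neopentyl-type enolate may be acylated on oxygen, or proton transfer from the product may stop the reaction early. The fallback sets out from 4 and comes back at 7, forming the C–C bond by aldol addition and adjusting the oxidation level afterwards. The enolate of 4 (LDA, THF, −78 °C) is added to acetaldehyde to give ethyl 2-(1-hydroxyethyl)-3,3-dimethylhex-5-enoate F4 as a diastereomer mixture, and oxidation of the secondary alcohol with Dess–Martin periodinane in CH2Cl2 gives 7.

Step 12. What may go wrong: the stabilised ylide may add too slowly to the α-quaternary, doubly flanked aldehyde, so that thermal decomposition competes. The fallback sets out from 18 and comes back at 20, replacing olefination by aldol addition and elimination. The lithium enolate of acetone (LDA, THF, −78 °C) adds to 18 to give 4-hydroxy-4-[(1R,4S,6R)-4-[(tert-butyldimethylsilyl)oxy]-2,2,6-trimethyl-7-oxabicyclo[4.1.0]heptan-1-yl]butan-2-one F5. Treatment with MsCl and excess Et3N in CH2Cl2 (0 °C → rt) forms 3-oxo-1-[(1R,4S,6R)-4-[(tert-butyldimethylsilyl)oxy]-2,2,6-trimethyl-7-oxabicyclo[4.1.0]heptan-1-yl]butyl methanesulfonate F6, which eliminates in the same flask (E1cB) to the (E)-enone 20.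

**Further compounds**

F1 | step 5 | (4R,6R)-4-hydroxy-2,2,6-trimethylcyclohexan-1-one | O[C@H]1CC(C)(C)C(=O)[C@H](C)C1
F2 | step 5 | (4R,6R)-4-[(tert-butyldimethylsilyl)oxy]-2,2,6-trimethylcyclohexan-1-one | CC(C)(C)[Si](C)(C)O[C@H]1CC(C)(C)C(=O)[C@H](C)C1
F3 | step 5 | (4R)-4-[(tert-butyldimethylsilyl)oxy]-2,6,6-trimethylcyclohex-1-en-1-yl trifluoromethanesulfonate | CC(C)(C)[Si](C)(C)O[C@H]1CC(C)(C)C(OS(=O)(=O)C(F)(F)F)=C(C)C1
F4 | step 3 | ethyl 2-(1-hydroxyethyl)-3,3-dimethylhex-5-enoate | CCOC(=O)C(C(C)O)C(C)(C)CC=C
F5 | step 12 | 4-hydroxy-4-[(1R,4S,6R)-4-[(tert-butyldimethylsilyl)oxy]-2,2,6-trimethyl-7-oxabicyclo[4.1.0]heptan-1-yl]butan-2-one | CC(C)(C)[Si](C)(C)O[C@H]1CC(C)(C)[C@]2(C(O)CC(C)=O)O[C@]2(C)C1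
F6 | step 12 | 3-oxo-1-[(1R,4S,6R)-4-[(tert-butyldimethylsilyl)oxy]-2,2,6-trimethyl-7-oxabicyclo[4.1.0]heptan-1-yl]butyl methanesulfonate | CC(C)(C)[Si](C)(C)O[C@H]1CC(C)(C)[C@]2(C(OS(C)(=O)=O)CC(C)=O)O[C@]2(C)C1
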